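**Retrosynthetic overview**
1. The last bonds made are C4–O and C5–O: a new hydroxyl-anchored zinc peroxide epoxidation of the macrocyclic 4Z-enone sets C4 and C5. The C8–O tiglate comes from an invertive Mitsunobu esterification.
2. The ten-membered carbocycle is closed at C3–C4 by an intramolecular Nozaki–Hiyama–Kishi coupling (Z-vinyl iodide plus aldehyde), followed by allylic oxidation to the 3-ketone.
3. The lactone C–O bond is made first, as the ester of an iodo dienol with 2-(bromomethyl)acrylic acid; ring-closing metathesis gives a 3-(bromomethyl)butenolide, and an indium Barbier allylation (C7–C8) converts it into the trans-fused α-methylene lactone.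
4. The eastern aldehyde (C8–C10, C1–C3) comes from anti-crotylation of propane-1,3-diol (sets C1 and C10), then acetonide formation, hydroboration and oxidation.
5. Ring order: butenolide, then α-methylene-γ-lactone, then ten-membered ring, then epoxide.

Assumption: atom labels C1–C15 follow germacrane numbering of the target (lactone carbonyl C12, exocyclic methylene C13, methyl C14 on C10, methyl C15 on C4).

**Step 1**
Reactants: 1 but-2-yn-1-ol
Product: 3 (2Z)-3-iodobut-2-en-1-ol, via cyclic sodium alkenylalanate 2 (not isolated)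
Conditions: Red-Al (NaAlH2(OCH2CH2OMe)2, 1.4 equiv), THF, 0 °C to rt; then I2, −78 to 0 °C
Reagents that add atoms: iodine, II
Why: Alkoxide-directed trans-hydroalumination of the propargylic alcohol puts aluminium on the carbon that becomes C4, cis to the CH2O group, and iodinolysis with retention gives the Z-vinyl iodide (hydrometalation–iodination).

**Step 2**
Reactants: 3 (2Z)-3-iodobut-2-en-1-ol
Product: 4 (2Z)-3-iodobut-2-enal
Conditions: MnO2 (activated, 15 equiv), CH2Cl2, rt, dark
Reagents that add atoms: none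
Why: MnO2 oxidises the primary allylic alcohol to the enal without touching the vinyl iodide (allylic oxidation), and the labile Z-enal is used at once.

**Step 3**
Reactants: 4 (2Z)-3-iodobut-2-enal
Product: 5 (3S,4Z)-5-iodohexa-1,4-dien-3-ol
Conditions: Zn(CH=CH2)2 (from CH2=CHMgBr and ZnCl2, salts removed with 1,4-dioxane), (−)-MIB (5 mol %), toluene, −20 °C; aq NH4Cl
Reagents that add atoms: divinylzinc, C=C[Zn]C=C
Why: Amino-alcohol-catalysed enantioselective 1,2-addition of a vinylzinc reagent to the aldehyde, in which (−)-MIB directs attack to the Si face and sets the carbinol (future C6) as S.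

**Step 4**
Reactants: 5 (3S,4Z)-5-iodohexa-1,4-dien-3-ol; 6 2-(bromomethyl)prop-2-enoic acid
Product: 7 (3S,4Z)-5-iodohexa-1,4-dien-3-yl 2-(bromomethyl)prop-2-enoate
Conditions: DCC, DMAP (5 mol %), CH2Cl2, −20 to 0 °C
Reagents that add atoms: none
Why: Steglich esterification builds the lactone C12–O–C6 bond before any ring is closed and touches no stereocentre.

**Step 5**
Reactants: 7 (3S,4Z)-5-iodohexa-1,4-dien-3-yl 2-(bromomethyl)prop-2-enoate
Product: 8 (5S)-3-(bromomethyl)-5-[(1Z)-2-iodoprop-1-en-1-yl]furan-2(5H)-one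
Conditions: second-generation Grubbs catalyst (H2IMes)(PCy3)Cl2Ru=CHPh (5 mol %), CH2Cl2 (5 mM), 40 °C
Reagents that add atoms: none
Why: Ring-closing metathesis of the vinyl group with the 1,1-disubstituted acrylate closes the five-membered butenolide, while the trisubstituted iodoalkene does not take part.

**Step 6**
Reactants: 9 propane-1,3-diol; 10 but-3-en-2-yl acetate (racemic)
Product: 11 (3R,4S)-4-methylhex-5-ene-1,3-diol
Conditions: [Ir(cod)Cl]2 (2.5 mol %), (S)-SEGPHOS (5 mol %), 4-cyano-3-nitrobenzoic acid (10 mol %), Cs2CO3 (20 mol %), 9 (4 equiv), THF, 90 °C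
Reagents that add atoms: none
Why: Iridium-catalysed transfer-hydrogenative anti-crotylation at the alcohol oxidation level (Krische crotylation), in which the E-crotyliridium adds to the transient aldehyde through a chair transition state and the (S)-ligand sets C1 as R and C10 as S; excess diol limits double crotylation.

**Step 7**
Reactants: 11 (3R,4S)-4-methylhex-5-ene-1,3-diol
Product: 12 (4R)-4-[(2S)-but-3-en-2-yl]-2,2-dimethyl-1,3-dioxane
Conditions: Me2C(OMe)2, PPTS (cat.), CH2Cl2, rt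
Reagents that add atoms: 2,2-dimethoxypropane, COC(C)(C)OC
Why: Acid-catalysed transketalisation gives the six-membered acetonide of the 1,3-diol and leaves both stereocentres unchanged.

**Step 8**
Reactants: 12 (4R)-4-[(2S)-but-3-en-2-yl]-2,2-dimethyl-1,3-dioxane
Product: 14 (3S)-3-[(4R)-2,2-dimethyl-1,3-dioxan-4-yl]butan-1-ol, via B-alkyl-9-BBN adduct 13 (not isolated)
Conditions: 9-BBN, THF, 0 °C to rt; then NaOH, H2O2, 0 °C
Reagents that add atoms: hydrogen peroxide, OO
Why: Anti-Markovnikov hydroboration of the terminal alkene with 9-BBN and oxidation of the C–B bond gives the primary alcohol at C8 without affecting a stereocentre (hydroboration–oxidation).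

**Step 9**
Reactants: 14 (3S)-3-[(4R)-2,2-dimethyl-1,3-dioxan-4-yl]butan-1-ol
Product: 15 (3S)-3-[(4R)-2,2-dimethyl-1,3-dioxan-4-yl]butanal
Conditions: Dess–Martin periodinane, NaHCO3, CH2Cl2, 0 °C to rt
Reagents that add atoms: none
Why: Buffered Dess–Martin oxidation gives the C8 aldehyde, which has no α-stereocentre to epimerise.

**Step 10**
Reactants: 8 (5S)-3-(bromomethyl)-5-[(1Z)-2-iodoprop-1-en-1-yl]furan-2(5H)-one; 15 (3S)-3-[(4R)-2,2-dimethyl-1,3-dioxan-4-yl]butanal
Product: 16 (4R,5S)-4-[(1S,3S)-3-[(4R)-2,2-dimethyl-1,3-dioxan-4-yl]-1-hydroxybutyl]-5-[(1Z)-2-iodoprop-1-en-1-yl]-3-methylideneoxolan-2-one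
Conditions: In powder (1.5 equiv), THF/H2O 1:1, rt
Reagents that add atoms: none
Why: Indium-mediated Barbier allylation in which the allylindium formed at C13 adds through C7 in a chair Zimmerman–Traxler transition state, anti to the C6 substituent (trans-lactone, C7 R); the ring-locked E-type geometry gives the anti carbinol (C8 S) and moves the double bond to the exocyclic position.

**Step 11**
Reactants: 16 (the 8S alcohol from step 10); 17 (2E)-2-methylbut-2-enoic acid (tiglic acid)
Product: 18 (1R,3S)-3-[(4R)-2,2-dimethyl-1,3-dioxan-4-yl]-1-[(2S,3R)-2-[(1Z)-2-iodoprop-1-en-1-yl]-4-methylidene-5-oxooxolan-3-yl]butyl (2E)-2-methylbut-2-enoate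
Conditions: PPh3, DIAD, toluene, 0 °C to rt
Reagents that add atoms: none
Why: Mitsunobu esterification forms the C8–O bond by SN2 displacement of the alkoxyphosphonium by tiglate with inversion, turning the 8S alcohol into the 8R (8β) tiglate.

**Step 12**
Reactants: 18 (the acetonide tiglate from step 11)
Product: 19 (1R,3S,4R)-4,6-dihydroxy-1-[(2S,3R)-2-[(1Z)-2-iodoprop-1-en-1-yl]-4-methylidene-5-oxooxolan-3-yl]-3-methylhexyl (2E)-2-methylbut-2-enoate
Conditions: AcOH/THF/H2O 3:1:1, 40 °C
Reagents that add atoms: none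
Why: Mild acid hydrolysis removes the acetonide, and the esters, the vinyl iodide and the α-methylene lactone are stable under these conditions.

**Step 13**
Reactants: 19 (the diol from step 12)
Product: 20 (1R,3S,4R)-4-hydroxy-1-[(2S,3R)-2-[(1Z)-2-iodoprop-1-en-1-yl]-4-methylidene-5-oxooxolan-3-yl]-3-methyl-6-oxohexyl (2E)-2-methylbut-2-enoate
Conditions: TEMPO (20 mol %), PhI(OAc)2, CH2Cl2, rt
Reagents that add atoms: none
Why: The oxoammonium oxidation (TEMPO/PhI(OAc)2) takes the primary C3 alcohol to the aldehyde and leaves the secondary C1 hydroxyl alone.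

**Step 14**
Reactants: 20 (the hydroxy aldehyde from step 13)
Product: 21 (4Z)-1β,3ξ-dihydroxy-8β-[(2E)-2-methylbut-2-enoyloxy]-10αH-germacra-4,11(13)-dien-12,6α-olide (C3 epimers)
Conditions: CrCl2 (8 equiv), NiCl2 (2 mol %), DMSO/THF 3:1, 2 mM, rt
Reagents that add atoms: none
Why: Intramolecular Nozaki–Hiyama–Kishi reaction in which nickel activates the vinyl iodide and the resulting alkenylchromium species adds only to the aldehyde with retention of the Z geometry, closing the ten-membered ring at C3–C4; the C3 carbinol forms as a mixture that is removed in step 15.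

**Step 15**
Reactants: 21 (the macrocyclic diol from step 14)
Product: 22 (4Z)-1β-hydroxy-3-oxo-8β-[(2E)-2-methylbut-2-enoyloxy]-10αH-germacra-4,11(13)-dien-12,6α-olide
Conditions: MnO2 (activated, 20 equiv), CH2Cl2, rt
Reagents that add atoms: none
Why: MnO2 oxidises only the allylic C3 alcohol (allylic oxidation), so both C3 epimers converge on the Z-enone and the saturated C1 hydroxyl is kept.

**Step 16**
Reactants: 22 (the β-hydroxy Z-enone from step 15)
Product: 23 (1R,4R,5R,6S,7R,8R,10S)-4β,5β-epoxy-1β-hydroxy-3-oxo-8β-[(2E)-2-methylbut-2-enoyloxy]-10αH-germacr-11(13)-en-12,6α-olide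
Conditions: Et2Zn (1.1 equiv), tBuOOH (2.3 equiv, decane), toluene, −20 °C, 30 min [gives Zn(OOtBu)2]; then 22, 4 Å MS, −20 to 0 °C
Reagents that add atoms: tert-butyl hydroperoxide, CC(C)(C)OO
Why: Proposed new method: the C1 hydroxyl exchanges onto Zn(OOtBu)2 to give a zinc alkoxide–alkylperoxide that chelates the C3 ketone like a zinc aldolate, which activates the enone and delivers the peroxide oxygen intramolecularly to C5 from the β-face where the 1β-alkoxide holds the metal, and the zinc enolate closes the oxirane with loss of tert-butoxide before C4–C5 rotation, so the cis (4R,5R) epoxide should form while the unanchored α-methylene lactone and tiglate stay untouched; the closest known reaction type is the Weitz–Scheffer epoxidation of enones with zinc or lanthanide alkylperoxides carried by an external amino-alcohol or binaphthol ligand, together with hydroxyl-directed epoxidation.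

**Compound list**
1 | but-2-yn-1-ol | CC#CCO | starting material
2 | cyclic sodium alkenylalanate (sodium 2,2-bis(2-methoxyethoxy)-3-methyl-2,5-dihydro-1,2-oxaluminol-2-uide, not isolated) | CC1=CCO[Al-]1(OCCOC)OCCOC.[Na+] | intermediate
3 | (2Z)-3-iodobut-2-en-1-ol | OC/C=C(C)\I | intermediate
4 | (2Z)-3-iodobut-2-enal | O=C/C=C(C)\I | intermediate
5 | (3S,4Z)-5-iodohexa-1,4-dien-3-ol | O[C@H](/C=C(C)\I)C=C | intermediate
6 | 2-(bromomethyl)prop-2-enoic acid | C=C(CBr)C(=O)O | starting material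
7 | (3S,4Z)-5-iodohexa-1,4-dien-3-yl 2-(bromomethyl)prop-2-enoate | C=C(CBr)C(=O)O[C@H](/C=C(C)\I)C=C | intermediate
8 | (5S)-3-(bromomethyl)-5-[(1Z)-2-iodoprop-1-en-1-yl]furan-2(5H)-one | O=C1O[C@H](/C=C(C)\I)C=C1CBr | intermediate
9 | propane-1,3-diol | OCCCO | starting material
10 | but-3-en-2-yl acetate (racemic) | CC(OC(C)=O)C=C | starting material
11 | (3R,4S)-4-methylhex-5-ene-1,3-diol | C=C[C@H](C)[C@H](O)CCO | intermediate
12 | (4R)-4-[(2S)-but-3-en-2-yl]-2,2-dimethyl-1,3-dioxane | C=C[C@H](C)[C@H]1CCOC(C)(C)O1 | intermediate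
13 | 9-[(3S)-3-[(4R)-2,2-dimethyl-1,3-dioxan-4-yl]butyl]-9-borabicyclo[3.3.1]nonane (not isolated) | C1CC2CCCC(C1)B2CC[C@H](C)[C@H]1CCOC(C)(C)O1 | intermediate
14 | (3S)-3-[(4R)-2,2-dimethyl-1,3-dioxan-4-yl]butan-1-ol | OCC[C@H](C)[C@H]1CCOC(C)(C)O1 | intermediate
15 | (3S)-3-[(4R)-2,2-dimethyl-1,3-dioxan-4-yl]butanal | O=CC[C@H](C)[C@H]1CCOC(C)(C)O1 | intermediate
16 | (4R,5S)-4-[(1S,3S)-3-[(4R)-2,2-dimethyl-1,3-dioxan-4-yl]-1-hydroxybutyl]-5-[(1Z)-2-iodoprop-1-en-1-yl]-3-methylideneoxolan-2-one | C=C1C(=O)O[C@H](/C=C(C)\I)[C@H]1[C@@H](O)C[C@H](C)[C@H]2CCOC(C)(C)O2 | intermediate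
17 | (2E)-2-methylbut-2-enoic acid (tiglic acid) | C/C=C(\C)C(=O)O | starting material
18 | (1R,3S)-3-[(4R)-2,2-dimethyl-1,3-dioxan-4-yl]-1-[(2S,3R)-2-[(1Z)-2-iodoprop-1-en-1-yl]-4-methylidene-5-oxooxolan-3-yl]butyl (2E)-2-methylbut-2-enoate | C=C1C(=O)O[C@H](/C=C(C)\I)[C@H]1[C@H](OC(=O)/C(C)=C/C)C[C@H](C)[C@H]2CCOC(C)(C)O2 | intermediate
19 | (1R,3S,4R)-4,6-dihydroxy-1-[(2S,3R)-2-[(1Z)-2-iodoprop-1-en-1-yl]-4-methylidene-5-oxooxolan-3-yl]-3-methylhexyl (2E)-2-methylbut-2-enoate | C=C1C(=O)O[C@H](/C=C(C)\I)[C@H]1[C@H](OC(=O)/C(C)=C/C)C[C@H](C)[C@H](O)CCO | intermediate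
20 | (1R,3S,4R)-4-hydroxy-1-[(2S,3R)-2-[(1Z)-2-iodoprop-1-en-1-yl]-4-methylidene-5-oxooxolan-3-yl]-3-methyl-6-oxohexyl (2E)-2-methylbut-2-enoate | C=C1C(=O)O[C@H](/C=C(C)\I)[C@H]1[C@H](OC(=O)/C(C)=C/C)C[C@H](C)[C@H](O)CC=O | intermediate
21 | (4Z)-1β,3ξ-dihydroxy-8β-[(2E)-2-methylbut-2-enoyloxy]-10αH-germacra-4,11(13)-dien-12,6α-olide (C3 epimers) | C=C1C(=O)O[C@H]2[C@H]1[C@H](OC(=O)/C(C)=C/C)C[C@H](C)[C@H](O)CC(O)/C(C)=C\2 | intermediate
22 | (4Z)-1β-hydroxy-3-oxo-8β-[(2E)-2-methylbut-2-enoyloxy]-10αH-germacra-4,11(13)-dien-12,6α-olide | C=C1C(=O)O[C@H]2[C@H]1[C@H](OC(=O)/C(C)=C/C)C[C@H](C)[C@H](O)CC(=O)/C(C)=C\2 | intermediate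
23 | (1R,4R,5R,6S,7R,8R,10S)-4β,5β-epoxy-1β-hydroxy-3-oxo-8β-[(2E)-2-methylbut-2-enoyloxy]-10αH-germacr-11(13)-en-12,6α-olide | C=C1C(=O)O[C@H]2[C@H]1[C@H](OC(=O)/C(C)=C/C)C[C@H](C)[C@H](O)CC(=O)[C@]1(C)O[C@H]21 | target

**Step count and risks**
Total step count: 16. Longest linear sequence: 12 steps (steps 1–5, then 10–16, from but-2-yn-1-ol).

The three steps most likely to fail:

Step 16 (the proposed new epoxidation). The zinc peroxide may also attack the α-methylene lactone, the β-hydroxy ketone may undergo retro-aldol cleavage, or the wrong face or the trans-epoxide may form. The fallback uses known chemistry and sets out from 22. Thiophenol with catalytic Et3N adds selectively to the unhindered exocyclic methylene to give the 13-phenylsulfanyl adduct F1, which masks the lactone. A classical Weitz–Scheffer epoxidation (tBuOOH, DBU, CH2Cl2, 0 °C) of the now unique enone gives the epoxy ketone sulfide F2. NaIO4 in MeOH/H2O gives the sulfoxide F3, and heating in toluene at 110 °C over NaHCO3 eliminates it by syn-elimination and restores the α-methylene lactone, which brings the route back at 23.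

Step 14 (ten-membered ring closure by Nozaki–Hiyama–Kishi coupling). Ring strain next to the trans-fused lactone may favour oligomers or reduction of the iodide. The fallback changes the ring-closing reaction from a carbonyl addition to an acylation and sets out from 19. TEMPO/PhI(OAc)2 in MeCN/H2O oxidises the primary alcohol to the hydroxy acid F4. 2,2'-Dipyridyl disulfide and PPh3 give the S-pyridin-2-yl thioester F5. (Me3Sn)2 with Pd(PPh3)4 exchanges the iodide for tin with retention to give the Z-vinylstannane F6. A palladium-catalysed, copper-mediated thioester–stannane coupling (Pd2(dba)3, tri(2-furyl)phosphine, CuO2PPh2, THF, high dilution) then closes the ring directly to the enone and comes back to the route at 22.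

Step 11 (Mitsunobu inversion at the hindered C8 carbinol). Elimination towards C7 or poor conversion with the weakly acidic tiglic acid is possible, and this step also depends on the C8 configuration delivered by step 10. The fallback sets C8 by reagent control instead of displacement and sets out from 16. Buffered Dess–Martin oxidation gives the C8 ketone F7. Reduction with the (S)-Me-CBS oxazaborolidine and catecholborane at −78 °C gives the 8R alcohol F8. Yamaguchi esterification with 17 (2,4,6-trichlorobenzoyl chloride, Et3N, DMAP, toluene) with retention then comes back to the route at 18.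

**Further compounds**
F1 | step 16 | (4Z)-1β-hydroxy-3-oxo-13-(phenylsulfanyl)-8β-[(2E)-2-methylbut-2-enoyloxy]-10αH-germacr-4-en-12,6α-olide (C11 epimers) | c1ccc(SCC2C(=O)O[C@H]3[C@H]2[C@H](OC(=O)/C(C)=C/C)C[C@H](C)[C@H](O)CC(=O)/C(C)=C\3)cc1
F2 | step 16 | 4β,5β-epoxy-1β-hydroxy-3-oxo-13-(phenylsulfanyl)-8β-[(2E)-2-methylbut-2-enoyloxy]-10αH-germacran-12,6α-olide (C11 epimers) | c1ccc(SCC2C(=O)O[C@H]3[C@H]2[C@H](OC(=O)/C(C)=C/C)C[C@H](C)[C@H](O)CC(=O)[C@]2(C)O[C@H]32)cc1
F3 | step 16 | 4β,5β-epoxy-1β-hydroxy-3-oxo-13-(phenylsulfinyl)-8β-[(2E)-2-methylbut-2-enoyloxy]-10αH-germacran-12,6α-olide (C11 and sulfur epimers) | O=S(CC2C(=O)O[C@H]3[C@H]2[C@H](OC(=O)/C(C)=C/C)C[C@H](C)[C@H](O)CC(=O)[C@]2(C)O[C@H]32)c1ccccc1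
F4 | step 14 | (3R,4S,6R)-3-hydroxy-6-[(2S,3R)-2-[(1Z)-2-iodoprop-1-en-1-yl]-4-methylidene-5-oxooxolan-3-yl]-4-methyl-6-[(2E)-2-methylbut-2-enoyloxy]hexanoic acid | C=C1C(=O)O[C@H](/C=C(C)\I)[C@H]1[C@H](OC(=O)/C(C)=C/C)C[C@H](C)[C@H](O)CC(=O)O
F5 | step 14 | S-pyridin-2-yl (3R,4S,6R)-3-hydroxy-6-[(2S,3R)-2-[(1Z)-2-iodoprop-1-en-1-yl]-4-methylidene-5-oxooxolan-3-yl]-4-methyl-6-[(2E)-2-methylbut-2-enoyloxy]hexanethioate | C=C1C(=O)O[C@H](/C=C(C)\I)[C@H]1[C@H](OC(=O)/C(C)=C/C)C[C@H](C)[C@H](O)CC(=O)Sc1ccccn1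
F6 | step 14 | S-pyridin-2-yl (3R,4S,6R)-3-hydroxy-4-methyl-6-[(2E)-2-methylbut-2-enoyloxy]-6-[(2S,3R)-4-methylidene-5-oxo-2-[(1Z)-2-(trimethylstannyl)prop-1-en-1-yl]oxolan-3-yl]hexanethioate | C=C1C(=O)O[C@H](/C=C(C)\[Sn](C)(C)C)[C@H]1[C@H](OC(=O)/C(C)=C/C)C[C@H](C)[C@H](O)CC(=O)Sc1ccccn1
F7 | step 11 | (4S,5S)-4-[(3S)-3-[(4R)-2,2-dimethyl-1,3-dioxan-4-yl]butanoyl]-5-[(1Z)-2-iodoprop-1-en-1-yl]-3-methylideneoxolan-2-one | C=C1C(=O)O[C@H](/C=C(C)\I)[C@H]1C(=O)C[C@H](C)[C@H]2CCOC(C)(C)O2
F8 | step 11 | (4R,5S)-4-[(1R,3S)-3-[(4R)-2,2-dimethyl-1,3-dioxan-4-yl]-1-hydroxybutyl]-5-[(1Z)-2-iodoprop-1-en-1-yl]-3-methylideneoxolan-2-one | C=C1C(=O)O[C@H](/C=C(C)\I)[C@H]1[C@H](O)C[C@H](C)[C@H]2CCOC(C)(C)O2
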